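**Retrosynthetic overview**
- Target ⇐ fluoride desilylation of its octa‑TBS ether ⇐ palladium‑catalysed asymmetric C3‑prenylation of a 3‑aryl‑4‑hydroxycoumarin (sets C3).
- Pyranone ring (formed last) ⇐ lactonisation of a β‑keto ester ⇐ oxidation of the adduct of an intermolecular aldol addition (aryl acetate enolate + cyclohexenyl salicylaldehyde) that makes the C3–C4 bond and joins the two halves.
- Salicylaldehyde ⇐ ortho‑formylation of the one free phenol of the all‑cis cyclohexenyl ketone ⇐ kinetic protonation of the enolate of the all‑trans cycloadduct (inverts C4'').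
- Cyclohexene ring (formed first) ⇐ enantioselective borate‑catalysed Diels–Alder reaction of a dehydroprenyl diene (from 2,4,6‑trihydroxybenzaldehyde) with a 2'‑hydroxychalcone (from an aldol condensation).
- Ring order: cyclohexene, then pyranone; stereocentres: C3''/C5'' by cycloaddition, C4'' by protonation, C3 by allylation.

Assumption: the SMILES is taken literally, i.e. the three cyclohexene substituents are all cis (3''S,4''R,5''R; C3'' carries the chromane, C4'' the aroyl group, C5'' the aryl group) and chromane C3 is S; TBS = tert‑butyldimethylsilyl, Q = the all‑cis unit (1S,5R,6R)‑6‑[2,4‑bis(TBSO)benzoyl]‑5‑[2,4‑bis(TBSO)phenyl]‑3‑methylcyclohex‑2‑en‑1‑yl.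

**Route**

Step 1
Reactants: 1 2,4,6‑trihydroxybenzaldehyde
Product: 2 4‑(allyloxy)‑2,6‑dihydroxybenzaldehyde
Conditions: allyl bromide (1.0 equiv), KHCO3 (1.1 equiv), DMF, 40 °C
Reagents that add atoms: allyl bromide, C=CCBr
Why: Williamson etherification in which the weak base deprotonates only the 4‑OH, the most acidic hydroxyl and the one not hydrogen‑bonded to the formyl group (bis‑ether removed by chromatography).

Step 2
Reactants: 2 4‑(allyloxy)‑2,6‑dihydroxybenzaldehyde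
Product: 3 4‑(allyloxy)‑2,6‑bis(TBSO)benzaldehyde
Conditions: TBSCl (2.6 equiv), imidazole (5 equiv), DMAP (cat.), DMF, 40 °C
Reagents that add atoms: tert‑butyldimethylsilyl chloride, CC(C)(C)[Si](C)(C)Cl
Why: Silylation of both ortho phenols, silyl ethers being the one phenol protection that can be removed at the end without acid, base or hydrogenation.

Step 3
Reactants: 3 4‑(allyloxy)‑2,6‑bis(TBSO)benzaldehyde
Product: 4 (E)‑4‑[4‑(allyloxy)‑2,6‑bis(TBSO)phenyl]but‑3‑en‑2‑one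
Conditions: Ph3P=CHC(O)CH3 (1.5 equiv), toluene, 110 °C
Reagents that add atoms: 1‑(triphenylphosphoranylidene)propan‑2‑one, CC(=O)C=P(c1ccccc1)(c1ccccc1)c1ccccc1
Why: Wittig olefination with a stabilised ylide gives the (E)‑enone without the aqueous base of a Claisen–Schmidt condensation, which would cleave the aryl silyl ethers.

Step 4
Reactants: 4 (E)‑4‑[4‑(allyloxy)‑2,6‑bis(TBSO)phenyl]but‑3‑en‑2‑one
Product: 5 (E)‑1‑[4‑(allyloxy)‑2,6‑bis(TBSO)phenyl]‑3‑methylbuta‑1,3‑diene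
Conditions: Ph3PCH3Br (1.5 equiv), KOt‑Bu (1.4 equiv), THF, 0 °C → rt
Reagents that add atoms: methyltriphenylphosphonium bromide, C[P+](c1ccccc1)(c1ccccc1)c1ccccc1.[Br-]
Why: Wittig methylenation of the ketone by the unstabilised ylide gives the dehydroprenyl diene with the (E)‑styryl geometry unchanged.

Step 5
Reactants: 6 2,4‑dihydroxyacetophenone
Product: 7 1‑[4‑(TBSO)‑2‑hydroxyphenyl]ethanone
Conditions: TBSCl (1.05 equiv), imidazole (1.5 equiv), CH2Cl2, 0 °C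
Reagents that add atoms: tert‑butyldimethylsilyl chloride, CC(C)(C)[Si](C)(C)Cl
Why: Selective silylation of the 4‑OH, since the 2‑OH is chelated to the ketone and must stay free for boron chelation in the cycloaddition.

Step 6
Reactants: 8 2,4‑dihydroxybenzaldehyde
Product: 9 2,4‑bis(TBSO)benzaldehyde
Conditions: TBSCl (2.4 equiv), imidazole (4 equiv), DMF, rt
Reagents that add atoms: tert‑butyldimethylsilyl chloride, CC(C)(C)[Si](C)(C)Cl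
Why: Exhaustive silylation of both phenols gives a non‑enolisable aldehyde for the condensation.

Step 7
Reactants: 7 1‑[4‑(TBSO)‑2‑hydroxyphenyl]ethanone; 9 2,4‑bis(TBSO)benzaldehyde
Product: 11 (E)‑3‑[2,4‑bis(TBSO)phenyl]‑1‑[4‑(TBSO)‑2‑hydroxyphenyl]prop‑2‑en‑1‑one, via dilithium aldolate 10 (not isolated)
Conditions: LiN(SiMe3)2 (2.3 equiv), THF, −78 °C; then 9, −78 °C → rt
Reagents that add atoms: none
Why: Claisen–Schmidt aldol condensation run aprotically, the phenoxide‑enolate of the ketone adding to the aldehyde and the aldolate eliminating (E1cB) to the conjugated (E)‑chalcone without hydroxide in alcohol.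

Step 8
Reactants: 5 (E)‑1‑[4‑(allyloxy)‑2,6‑bis(TBSO)phenyl]‑3‑methylbuta‑1,3‑diene; 11 (E)‑3‑[2,4‑bis(TBSO)phenyl]‑1‑[4‑(TBSO)‑2‑hydroxyphenyl]prop‑2‑en‑1‑one
Product: 12 [(1S,2S,6R)‑2‑[4‑(allyloxy)‑2,6‑bis(TBSO)phenyl]‑6‑[2,4‑bis(TBSO)phenyl]‑4‑methylcyclohex‑3‑en‑1‑yl][4‑(TBSO)‑2‑hydroxyphenyl]methanone (exo adduct; all‑trans; 3''S,4''S,5''R)
Conditions: B(OPh)3 (30 mol %), (R)‑VANOL (30 mol %), 4 Å MS, PhCF3, 40 °C, diene in twofold excess (surplus recovered unchanged); chromatographic removal of the endo isomer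
Reagents that add atoms: none
Why: Diels–Alder reaction of the chalcone activated as a chiral 2'‑oxido borate, in which ortho/para regiochemistry puts the aryl‑bearing diene terminus next to the acyl carbon, the exo mode gives the all‑trans ring with the two aryl groups cis, and the VANOL pocket shields one enone face to set C3'' (S) and C5'' (R) (ligand antipode chosen by analogy and checked by CD, the mirror ligand giving the enantiomer).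

Step 9
Reactants: 12 exo adduct with free 2‑hydroxyl on the aroyl ring
Product: 13 [(1S,2S,6R)‑2‑[4‑(allyloxy)‑2,6‑bis(TBSO)phenyl]‑6‑[2,4‑bis(TBSO)phenyl]‑4‑methylcyclohex‑3‑en‑1‑yl][2,4‑bis(TBSO)phenyl]methanone
Conditions: TBSOTf (1.5 equiv), 2,6‑lutidine (3 equiv), CH2Cl2, 0 °C
Reagents that add atoms: tert‑butyldimethylsilyl triflate, CC(C)(C)[Si](C)(C)OS(=O)(=O)C(F)(F)F
Why: Silylation of the chelated phenol with the reactive triflate leaves the C4'' hydrogen as the only acidic site for the next step.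

Step 10
Reactants: 13 all‑trans ketone
Product: 15 1‑(allyloxy)‑3,5‑bis(TBSO)‑4‑Q‑benzene (all‑cis ketone; 3''S,4''R,5''R), via potassium enolate 14 (not isolated)
Conditions: KN(SiMe3)2 (1.5 equiv), THF, −78 → −30 °C; cannulate into AcOH (5 equiv)/THF, −78 °C
Reagents that add atoms: none
Why: Zimmerman‑type kinetic ketonisation, in which the two cis aryl groups at C3'' and C5'' block one face of the planar enolate so the proton arrives anti to both and the aroyl group ends cis to them (4''R), the contra‑thermodynamic all‑cis isomer (any recovered 13 is recycled).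

Step 11
Reactants: 15 1‑(allyloxy)‑3,5‑bis(TBSO)‑4‑Q‑benzene
Product: 16 3,5‑bis(TBSO)‑4‑Q‑phenol
Conditions: Pd(PPh3)4 (5 mol %), morpholine (5 equiv), THF, rt
Reagents that add atoms: none
Why: Tsuji–Trost deallylation, zerovalent palladium ionising the aryl allyl ether and morpholine trapping the allyl cation under neutral conditions that leave the silyl ethers, the hindered ketone and C4'' untouched.

Step 12
Reactants: 16 3,5‑bis(TBSO)‑4‑Q‑phenol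
Product: 18 2‑hydroxy‑4,6‑bis(TBSO)‑5‑Q‑benzaldehyde, via hydroxymethylphenol 17 (not isolated)
Conditions: MgCl2 (3 equiv), Et3N (5 equiv), (CH2O)n (6 equiv), THF, 65 °C
Reagents that add atoms: formaldehyde (as paraformaldehyde), C=O
Why: Casnati–Skattebøl ortho‑formylation, the magnesium phenoxide delivering formaldehyde only ortho to the single free phenol and a second formaldehyde oxidising the benzylic alkoxide by hydride transfer; the two ortho sites are equivalent by rotation about the aryl–C3'' bond.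

Step 13
Reactants: 18 2‑hydroxy‑4,6‑bis(TBSO)‑5‑Q‑benzaldehyde
Product: 19 2‑(allyloxy)‑4,6‑bis(TBSO)‑5‑Q‑benzaldehyde
Conditions: allyl alcohol (2 equiv), PPh3 (1.5 equiv), DIAD (1.5 equiv), THF, 0 °C → rt
Reagents that add atoms: allyl alcohol, C=CCO
Why: Mitsunobu etherification of the acidic salicylaldehyde phenol under neutral conditions masks it with a group that palladium removes later without touching the silyl ethers.

Step 14
Reactants: 20 2,4‑dihydroxyphenylacetic acid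
Product: 21 methyl 2‑(2,4‑dihydroxyphenyl)acetate
Conditions: MeOH, H2SO4 (cat.), reflux
Reagents that add atoms: methanol, CO
Why: Fischer esterification, excess methanol holding the open ester rather than the benzofuranone.

Step 15
Reactants: 21 methyl 2‑(2,4‑dihydroxyphenyl)acetate
Product: 22 methyl 2‑[2,4‑bis(TBSO)phenyl]acetate
Conditions: TBSCl (2.4 equiv), imidazole (4 equiv), DMF, rt
Reagents that add atoms: tert‑butyldimethylsilyl chloride, CC(C)(C)[Si](C)(C)Cl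
Why: Silylation of both phenols gives the enolisable ester partner in the same protecting‑group set as the rest of the molecule.

Step 16
Reactants: 22 methyl 2‑[2,4‑bis(TBSO)phenyl]acetate; 19 2‑(allyloxy)‑4,6‑bis(TBSO)‑5‑Q‑benzaldehyde
Product: 24 methyl 3‑[2‑(allyloxy)‑4,6‑bis(TBSO)‑5‑Q‑phenyl]‑2‑[2,4‑bis(TBSO)phenyl]‑3‑hydroxypropanoate (mixture of C2/C3 epimers), via lithium ester enolate 23 (not isolated)
Conditions: LiN(i‑Pr)2 (1.6 equiv), ester in excess (1.7 equiv), THF, −78 °C; then the aldehyde, −78 °C, 20 min; AcOH, −78 °C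
Reagents that add atoms: none
Why: Intermolecular aldol addition of the lithium ester enolate to the hindered, non‑enolisable aldehyde forms the future C3–C4 bond and joins the two halves; both new stereocentres are erased later and the cold quench prevents retro‑aldol and O‑to‑O silyl migration.

Step 17
Reactants: 24 aldol adduct (used crude)
Product: 25 methyl 3‑[2‑(allyloxy)‑4,6‑bis(TBSO)‑5‑Q‑phenyl]‑2‑[2,4‑bis(TBSO)phenyl]‑3‑oxopropanoate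
Conditions: Dess–Martin periodinane (1.5 equiv), NaHCO3 (4 equiv), CH2Cl2, 0 °C → rt
Reagents that add atoms: none
Why: Dess–Martin oxidation of the benzylic alcohol under buffered, non‑basic conditions gives the β‑keto ester and removes both aldol stereocentres from the problem.

Step 18
Reactants: 25 β‑keto ester with allyl‑protected ortho phenol
Product: 27 3‑[2,4‑bis(TBSO)phenyl]‑4‑hydroxy‑5,7‑bis(TBSO)‑6‑Q‑2H‑chromen‑2‑one, via free phenol keto ester 26 (not isolated)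
Conditions: Pd(PPh3)4 (5 mol %), morpholine (5 equiv), THF, rt; evaporate; DMAP (0.2 equiv), toluene, 80 °C; pH 4 work‑up
Reagents that add atoms: none
Why: Tsuji–Trost deallylation frees the only phenol ortho to the ketone, which lactonises onto the methyl ester (transesterification) to the 4‑hydroxycoumarin, so the pyranone closes on the correct oxygen.

Step 19
Reactants: 27 3‑aryl‑4‑hydroxycoumarin
Product: 28 (3S)‑3‑[2,4‑bis(TBSO)phenyl]‑3‑(3‑methylbut‑2‑en‑1‑yl)‑5,7‑bis(TBSO)‑6‑Q‑chromane‑2,4‑dione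
Conditions: prenyl methyl carbonate (1.5 equiv), Pd2(dba)3·CHCl3 (2.5 mol %), (R,R)‑DACH‑phenyl Trost ligand (7.5 mol %), CH2Cl2, 0 °C → rt
Reagents that add atoms: 3‑methylbut‑2‑en‑1‑yl methyl carbonate, COC(=O)OCC=C(C)C
Why: Palladium‑catalysed asymmetric allylic alkylation (Tsuji–Trost), the soft coumarin enolate attacking the unsubstituted terminus of the prenyl–palladium cation at C3 (O‑prenylation is reversible) while the chiral diphosphine pocket selects the enolate face for 3S (ligand sense to be confirmed on the first run, the C3 epimer being a separable diastereomer).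

Step 20
Reactants: 28 octa‑TBS ether
Product: 29 (3S)‑3‑(2,4‑dihydroxyphenyl)‑6‑[(1S,5R,6R)‑6‑(2,4‑dihydroxybenzoyl)‑5‑(2,4‑dihydroxyphenyl)‑3‑methylcyclohex‑2‑en‑1‑yl]‑5,7‑dihydroxy‑3‑(3‑methylbut‑2‑en‑1‑yl)chromane‑2,4‑dione
Conditions: HF·pyridine (excess), pyridine, THF, 0 °C → rt
Reagents that add atoms: none
Why: Fluoride desilylation of the eight aryl silyl ethers under buffered conditions that spare the β‑keto lactone, both alkenes and the epimerisable C4'' centre.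

**Compound list**

1 | 2,4,6‑trihydroxybenzaldehyde | O=Cc1c(O)cc(O)cc1O | starting material
2 | 4‑(allyloxy)‑2,6‑dihydroxybenzaldehyde | O=Cc1c(O)cc(OCC=C)cc1O | intermediate
3 | 4‑(allyloxy)‑2,6‑bis(TBSO)benzaldehyde | O=Cc1c(O[Si](C)(C)C(C)(C)C)cc(OCC=C)cc1O[Si](C)(C)C(C)(C)C | intermediate
4 | (E)‑4‑[4‑(allyloxy)‑2,6‑bis(TBSO)phenyl]but‑3‑en‑2‑one | CC(=O)/C=C/c1c(O[Si](C)(C)C(C)(C)C)cc(OCC=C)cc1O[Si](C)(C)C(C)(C)C | intermediate
5 | (E)‑1‑[4‑(allyloxy)‑2,6‑bis(TBSO)phenyl]‑3‑methylbuta‑1,3‑diene | C=C(C)/C=C/c1c(O[Si](C)(C)C(C)(C)C)cc(OCC=C)cc1O[Si](C)(C)C(C)(C)C | intermediate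
6 | 2,4‑dihydroxyacetophenone | CC(=O)c1ccc(O)cc1O | starting material
7 | 1‑[4‑(TBSO)‑2‑hydroxyphenyl]ethanone | CC(=O)c1ccc(O[Si](C)(C)C(C)(C)C)cc1O | intermediate
8 | 2,4‑dihydroxybenzaldehyde | O=Cc1ccc(O)cc1O | starting material
9 | 2,4‑bis(TBSO)benzaldehyde | O=Cc1ccc(O[Si](C)(C)C(C)(C)C)cc1O[Si](C)(C)C(C)(C)C | intermediate
10 | dilithium salt of 3‑[2,4‑bis(TBSO)phenyl]‑3‑hydroxy‑1‑[4‑(TBSO)‑2‑hydroxyphenyl]propan‑1‑one (racemic) | [Li+].[Li+].[O-]C(CC(=O)c1ccc(O[Si](C)(C)C(C)(C)C)cc1[O-])c1ccc(O[Si](C)(C)C(C)(C)C)cc1O[Si](C)(C)C(C)(C)C | intermediate (not isolated)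
11 | (E)‑3‑[2,4‑bis(TBSO)phenyl]‑1‑[4‑(TBSO)‑2‑hydroxyphenyl]prop‑2‑en‑1‑one | O=C(/C=C/c1ccc(O[Si](C)(C)C(C)(C)C)cc1O[Si](C)(C)C(C)(C)C)c1ccc(O[Si](C)(C)C(C)(C)C)cc1O | intermediate
12 | [(1S,2S,6R)‑2‑[4‑(allyloxy)‑2,6‑bis(TBSO)phenyl]‑6‑[2,4‑bis(TBSO)phenyl]‑4‑methylcyclohex‑3‑en‑1‑yl][4‑(TBSO)‑2‑hydroxyphenyl]methanone (all‑trans) | C=CCOc1cc(O[Si](C)(C)C(C)(C)C)c([C@H]3C=C(C)C[C@@H](c4ccc(O[Si](C)(C)C(C)(C)C)cc4O[Si](C)(C)C(C)(C)C)[C@@H]3C(=O)c5ccc(O[Si](C)(C)C(C)(C)C)cc5O)c(O[Si](C)(C)C(C)(C)C)c1 | intermediate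
13 | [(1S,2S,6R)‑2‑[4‑(allyloxy)‑2,6‑bis(TBSO)phenyl]‑6‑[2,4‑bis(TBSO)phenyl]‑4‑methylcyclohex‑3‑en‑1‑yl][2,4‑bis(TBSO)phenyl]methanone (all‑trans) | C=CCOc1cc(O[Si](C)(C)C(C)(C)C)c([C@H]3C=C(C)C[C@@H](c4ccc(O[Si](C)(C)C(C)(C)C)cc4O[Si](C)(C)C(C)(C)C)[C@@H]3C(=O)c5ccc(O[Si](C)(C)C(C)(C)C)cc5O[Si](C)(C)C(C)(C)C)c(O[Si](C)(C)C(C)(C)C)c1 | intermediate
14 | potassium enolate of 13 (C4'' planar; C3'' and C5'' unchanged; enolate geometry not defined) | C=CCOc1cc(O[Si](C)(C)C(C)(C)C)c([C@H]3C=C(C)C[C@@H](c4ccc(O[Si](C)(C)C(C)(C)C)cc4O[Si](C)(C)C(C)(C)C)C3=C([O-])c5ccc(O[Si](C)(C)C(C)(C)C)cc5O[Si](C)(C)C(C)(C)C)c(O[Si](C)(C)C(C)(C)C)c1.[K+] | intermediate (not isolated)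
15 | 1‑(allyloxy)‑3,5‑bis(TBSO)‑4‑Q‑benzene (all‑cis ketone) | C=CCOc1cc(O[Si](C)(C)C(C)(C)C)c([C@H]3C=C(C)C[C@@H](c4ccc(O[Si](C)(C)C(C)(C)C)cc4O[Si](C)(C)C(C)(C)C)[C@H]3C(=O)c5ccc(O[Si](C)(C)C(C)(C)C)cc5O[Si](C)(C)C(C)(C)C)c(O[Si](C)(C)C(C)(C)C)c1 | intermediate
16 | 3,5‑bis(TBSO)‑4‑Q‑phenol | Oc1cc(O[Si](C)(C)C(C)(C)C)c([C@H]3C=C(C)C[C@@H](c4ccc(O[Si](C)(C)C(C)(C)C)cc4O[Si](C)(C)C(C)(C)C)[C@H]3C(=O)c5ccc(O[Si](C)(C)C(C)(C)C)cc5O[Si](C)(C)C(C)(C)C)c(O[Si](C)(C)C(C)(C)C)c1 | intermediate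
17 | 2‑(hydroxymethyl)‑3,5‑bis(TBSO)‑4‑Q‑phenol (present as its magnesium salt; drawn neutral) | Oc1cc(O[Si](C)(C)C(C)(C)C)c([C@H]3C=C(C)C[C@@H](c4ccc(O[Si](C)(C)C(C)(C)C)cc4O[Si](C)(C)C(C)(C)C)[C@H]3C(=O)c5ccc(O[Si](C)(C)C(C)(C)C)cc5O[Si](C)(C)C(C)(C)C)c(O[Si](C)(C)C(C)(C)C)c1CO | intermediate (not isolated)
18 | 2‑hydroxy‑4,6‑bis(TBSO)‑5‑Q‑benzaldehyde | Oc1cc(O[Si](C)(C)C(C)(C)C)c([C@H]3C=C(C)C[C@@H](c4ccc(O[Si](C)(C)C(C)(C)C)cc4O[Si](C)(C)C(C)(C)C)[C@H]3C(=O)c5ccc(O[Si](C)(C)C(C)(C)C)cc5O[Si](C)(C)C(C)(C)C)c(O[Si](C)(C)C(C)(C)C)c1C=O | intermediate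
19 | 2‑(allyloxy)‑4,6‑bis(TBSO)‑5‑Q‑benzaldehyde | C=CCOc1cc(O[Si](C)(C)C(C)(C)C)c([C@H]3C=C(C)C[C@@H](c4ccc(O[Si](C)(C)C(C)(C)C)cc4O[Si](C)(C)C(C)(C)C)[C@H]3C(=O)c5ccc(O[Si](C)(C)C(C)(C)C)cc5O[Si](C)(C)C(C)(C)C)c(O[Si](C)(C)C(C)(C)C)c1C=O | intermediate
20 | 2,4‑dihydroxyphenylacetic acid | OC(=O)Cc1ccc(O)cc1O | starting material
21 | methyl 2‑(2,4‑dihydroxyphenyl)acetate | COC(=O)Cc1ccc(O)cc1O | intermediate
22 | methyl 2‑[2,4‑bis(TBSO)phenyl]acetate | COC(=O)Cc1ccc(O[Si](C)(C)C(C)(C)C)cc1O[Si](C)(C)C(C)(C)C | intermediate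
23 | lithium enolate of 22 (geometry not defined) | [Li+].[O-]C(OC)=Cc1ccc(O[Si](C)(C)C(C)(C)C)cc1O[Si](C)(C)C(C)(C)C | intermediate (not isolated)
24 | methyl 3‑[2‑(allyloxy)‑4,6‑bis(TBSO)‑5‑Q‑phenyl]‑2‑[2,4‑bis(TBSO)phenyl]‑3‑hydroxypropanoate (C2/C3 epimers; centres left undefined) | C=CCOc1cc(O[Si](C)(C)C(C)(C)C)c([C@H]3C=C(C)C[C@@H](c4ccc(O[Si](C)(C)C(C)(C)C)cc4O[Si](C)(C)C(C)(C)C)[C@H]3C(=O)c5ccc(O[Si](C)(C)C(C)(C)C)cc5O[Si](C)(C)C(C)(C)C)c(O[Si](C)(C)C(C)(C)C)c1C(O)C(C(=O)OC)c6ccc(O[Si](C)(C)C(C)(C)C)cc6O[Si](C)(C)C(C)(C)C | intermediate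
25 | methyl 3‑[2‑(allyloxy)‑4,6‑bis(TBSO)‑5‑Q‑phenyl]‑2‑[2,4‑bis(TBSO)phenyl]‑3‑oxopropanoate (C2 undefined) | C=CCOc1cc(O[Si](C)(C)C(C)(C)C)c([C@H]3C=C(C)C[C@@H](c4ccc(O[Si](C)(C)C(C)(C)C)cc4O[Si](C)(C)C(C)(C)C)[C@H]3C(=O)c5ccc(O[Si](C)(C)C(C)(C)C)cc5O[Si](C)(C)C(C)(C)C)c(O[Si](C)(C)C(C)(C)C)c1C(=O)C(C(=O)OC)c6ccc(O[Si](C)(C)C(C)(C)C)cc6O[Si](C)(C)C(C)(C)C | intermediate
26 | methyl 3‑[2‑hydroxy‑4,6‑bis(TBSO)‑5‑Q‑phenyl]‑2‑[2,4‑bis(TBSO)phenyl]‑3‑oxopropanoate | Oc1cc(O[Si](C)(C)C(C)(C)C)c([C@H]3C=C(C)C[C@@H](c4ccc(O[Si](C)(C)C(C)(C)C)cc4O[Si](C)(C)C(C)(C)C)[C@H]3C(=O)c5ccc(O[Si](C)(C)C(C)(C)C)cc5O[Si](C)(C)C(C)(C)C)c(O[Si](C)(C)C(C)(C)C)c1C(=O)C(C(=O)OC)c6ccc(O[Si](C)(C)C(C)(C)C)cc6O[Si](C)(C)C(C)(C)C | intermediate (not isolated)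
27 | 3‑[2,4‑bis(TBSO)phenyl]‑4‑hydroxy‑5,7‑bis(TBSO)‑6‑Q‑2H‑chromen‑2‑one | O=C1Oc2cc(O[Si](C)(C)C(C)(C)C)c([C@H]3C=C(C)C[C@@H](c4ccc(O[Si](C)(C)C(C)(C)C)cc4O[Si](C)(C)C(C)(C)C)[C@H]3C(=O)c5ccc(O[Si](C)(C)C(C)(C)C)cc5O[Si](C)(C)C(C)(C)C)c(O[Si](C)(C)C(C)(C)C)c2C(O)=C1c6ccc(O[Si](C)(C)C(C)(C)C)cc6O[Si](C)(C)C(C)(C)C | intermediate
28 | (3S)‑3‑[2,4‑bis(TBSO)phenyl]‑3‑(3‑methylbut‑2‑en‑1‑yl)‑5,7‑bis(TBSO)‑6‑Q‑chromane‑2,4‑dione | CC(C)=CC[C@@]1(c6ccc(O[Si](C)(C)C(C)(C)C)cc6O[Si](C)(C)C(C)(C)C)C(=O)Oc2cc(O[Si](C)(C)C(C)(C)C)c([C@H]3C=C(C)C[C@@H](c4ccc(O[Si](C)(C)C(C)(C)C)cc4O[Si](C)(C)C(C)(C)C)[C@H]3C(=O)c5ccc(O[Si](C)(C)C(C)(C)C)cc5O[Si](C)(C)C(C)(C)C)c(O[Si](C)(C)C(C)(C)C)c2C1=O | intermediate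
29 | (3S)‑3‑(2,4‑dihydroxyphenyl)‑6‑[(1S,5R,6R)‑6‑(2,4‑dihydroxybenzoyl)‑5‑(2,4‑dihydroxyphenyl)‑3‑methylcyclohex‑2‑en‑1‑yl]‑5,7‑dihydroxy‑3‑(3‑methylbut‑2‑en‑1‑yl)chromane‑2,4‑dione | CC(C)=CC[C@@]1(c2ccc(O)cc2O)C(=O)Oc2cc(O)c([C@H]3C=C(C)C[C@@H](c4ccc(O)cc4O)[C@H]3C(=O)c3ccc(O)cc3O)c(O)c2C1=O | target

**Summary**

Total step count: 20. Longest linear sequence: 15 steps (1 → 2 → 3 → 4 → 5 → 12 → 13 → 15 → 16 → 18 → 19 → 24 → 25 → 27 → 28 → 29).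

Three steps most likely to fail:

Step 8 (exo‑selective, enantioselective cycloaddition of a diene whose aryl group carries two ortho silyloxy groups; the exo share or the ee may be low). The fallback sets out from 5 and comes back at 15, bypassing 11 to 14, and builds the all‑cis triad directly by suprafacial addition to a ring‑locked cis‑cinnamate. 7‑Hydroxycoumarin is silylated (TBSCl, imidazole) to 7‑(TBSO)coumarin F1. Diene 5 and F1 are combined at 13–15 kbar (CH2Cl2, 50 °C, BHT), high pressure being needed because coumarins are poor dienophiles; the endo mode places the diene aryl group cis to the lactone carbonyl and gives the racemic cis‑fused lactone, that is all‑cis lactone F2 and its mirror image ent‑lactone F3, which are separated by preparative chiral SFC. F2 is opened with MeNH(OMe)·HCl/AlMe3 to the phenolic Weinreb amide F4 and silylated (TBSOTf, 2,6‑lutidine) to the Weinreb amide F5. F5 is then treated with the Grignard reagent F7, made (Mg, LiCl, THF) from 1‑bromo‑2,4‑bis(TBSO)benzene F6 (4‑bromoresorcinol, TBSCl, imidazole), to give ketone 15.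

Step 10 (kinetic protonation; enolisation of the hindered ketone may be incomplete or the proton may return 13). The fallback sets out from 13 and comes back at 15, replacing proton transfer by hydrogen‑atom transfer. Enolate 14 is trapped with PhSeCl to the α‑phenylselanyl ketone F8 (either C4'' configuration serves). Bu3SnH with Et3B/air in toluene at −78 °C then gives the planar α‑keto radical, which takes hydrogen irreversibly from the bulky stannane on the face away from both aryl groups, giving 15.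

Step 19 (face selectivity and C‑ versus O‑selectivity at the crowded C3). The fallback sets out from 27 and comes back at 28. Mitsunobu O‑prenylation (3‑methylbut‑2‑en‑1‑ol, PPh3, DIAD) gives the 4‑(prenyloxy)coumarin F9. This undergoes a [1,3] O‑to‑C prenyl shift (ion‑pair recombination at the unsubstituted allyl terminus) catalysed by Sc(OTf)3 with a chiral N,N'‑dioxide ligand; the (3R) epimer F10 formed alongside 28 is a diastereomer and is removed by chromatography.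

Further compounds
F1 | step 8 | 7‑(TBSO)‑2H‑chromen‑2‑one | O=C1C=Cc2ccc(O[Si](C)(C)C(C)(C)C)cc2O1
F2 | step 8 | 7‑[4‑(allyloxy)‑2,6‑bis(TBSO)phenyl]‑9‑methyl‑3‑(TBSO)‑6a,7,10,10a‑tetrahydro‑6H‑benzo[c]chromen‑6‑one (cis‑fused; aryl cis to the lactone carbonyl; configuration of 15) | C=CCOc1cc(O[Si](C)(C)C(C)(C)C)c([C@H]3C=C(C)C[C@H]6c4ccc(O[Si](C)(C)C(C)(C)C)cc4OC(=O)[C@@H]36)c(O[Si](C)(C)C(C)(C)C)c1
F3 | step 8 | enantiomer of F2 | C=CCOc1cc(O[Si](C)(C)C(C)(C)C)c([C@@H]3C=C(C)C[C@@H]6c4ccc(O[Si](C)(C)C(C)(C)C)cc4OC(=O)[C@H]36)c(O[Si](C)(C)C(C)(C)C)c1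
F4 | step 8 | (1R,2S,6R)‑2‑[4‑(allyloxy)‑2,6‑bis(TBSO)phenyl]‑6‑[4‑(TBSO)‑2‑hydroxyphenyl]‑N‑methoxy‑N,4‑dimethylcyclohex‑3‑ene‑1‑carboxamide (all‑cis) | C=CCOc1cc(O[Si](C)(C)C(C)(C)C)c([C@H]3C=C(C)C[C@@H](c4ccc(O[Si](C)(C)C(C)(C)C)cc4O)[C@H]3C(=O)N(C)OC)c(O[Si](C)(C)C(C)(C)C)c1
F5 | step 8 | (1R,2S,6R)‑2‑[4‑(allyloxy)‑2,6‑bis(TBSO)phenyl]‑6‑[2,4‑bis(TBSO)phenyl]‑N‑methoxy‑N,4‑dimethylcyclohex‑3‑ene‑1‑carboxamide (all‑cis) | C=CCOc1cc(O[Si](C)(C)C(C)(C)C)c([C@H]3C=C(C)C[C@@H](c4ccc(O[Si](C)(C)C(C)(C)C)cc4O[Si](C)(C)C(C)(C)C)[C@H]3C(=O)N(C)OC)c(O[Si](C)(C)C(C)(C)C)c1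
F6 | step 8 | 1‑bromo‑2,4‑bis(TBSO)benzene | Brc1ccc(O[Si](C)(C)C(C)(C)C)cc1O[Si](C)(C)C(C)(C)C
F7 | step 8 | [2,4‑bis(TBSO)phenyl]magnesium bromide | Br[Mg]c1ccc(O[Si](C)(C)C(C)(C)C)cc1O[Si](C)(C)C(C)(C)C
F8 | step 10 | [(2R,6S)‑2‑[4‑(allyloxy)‑2,6‑bis(TBSO)phenyl]‑6‑[2,4‑bis(TBSO)phenyl]‑4‑methyl‑1‑(phenylselanyl)cyclohex‑3‑en‑1‑yl][2,4‑bis(TBSO)phenyl]methanone (C1 undefined) | C=CCOc1cc(O[Si](C)(C)C(C)(C)C)c([C@H]3C=C(C)C[C@@H](c4ccc(O[Si](C)(C)C(C)(C)C)cc4O[Si](C)(C)C(C)(C)C)C3([Se]c7ccccc7)C(=O)c5ccc(O[Si](C)(C)C(C)(C)C)cc5O[Si](C)(C)C(C)(C)C)c(O[Si](C)(C)C(C)(C)C)c1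
F9 | step 19 | 3‑[2,4‑bis(TBSO)phenyl]‑4‑[(3‑methylbut‑2‑en‑1‑yl)oxy]‑5,7‑bis(TBSO)‑6‑Q‑2H‑chromen‑2‑one | O=C1Oc2cc(O[Si](C)(C)C(C)(C)C)c([C@H]3C=C(C)C[C@@H](c4ccc(O[Si](C)(C)C(C)(C)C)cc4O[Si](C)(C)C(C)(C)C)[C@H]3C(=O)c5ccc(O[Si](C)(C)C(C)(C)C)cc5O[Si](C)(C)C(C)(C)C)c(O[Si](C)(C)C(C)(C)C)c2C(OCC=C(C)C)=C1c6ccc(O[Si](C)(C)C(C)(C)C)cc6O[Si](C)(C)C(C)(C)C
F10 | step 19 | (3R) epimer of 28 | CC(C)=CC[C@]1(c6ccc(O[Si](C)(C)C(C)(C)C)cc6O[Si](C)(C)C(C)(C)C)C(=O)Oc2cc(O[Si](C)(C)C(C)(C)C)c([C@H]3C=C(C)C[C@@H](c4ccc(O[Si](C)(C)C(C)(C)C)cc4O[Si](C)(C)C(C)(C)C)[C@H]3C(=O)c5ccc(O[Si](C)(C)C(C)(C)C)cc5O[Si](C)(C)C(C)(C)C)c(O[Si](C)(C)C(C)(C)C)c2C1=O
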